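**Retrosynthetic overview**
1. The target comes from one reductive operation on a bis(dithiane) tetrabenzyl ether that carries the bridge carbon as a carbinol. All C–S, O–benzyl and benzhydrylic C–O bonds become C–H or O–H.
2. Key cut: both ring A–CH2 bonds (aryl C6–Cα). Cα is a masked acyl anion (a lithiated 2-benzyl-1,3-dithiane). The aryl partner is a 3-methoxyaryne made from a C5 bromide, so carbon enters at C6 by cine substitution, on both rings in one flask.
3. The dibromo carbinol comes from commercial 2,2'-dihydroxy-4,4'-dimethoxybenzophenone by bromination, benzylation and hydride reduction. This ketone already holds the bridge carbon and the correct OH/OMe pattern.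
4. The nucleophile comes from 1,3-dithiane, used as a carbonyl linchpin, and O-benzylvanillyl chloride (Cα–Cβ bond).
5. Ring order: no ring of the target is built. All four benzene rings are bought, and the two dithiane rings are bought as 1,3-dithiane and destroyed in the last step.

Assumption: the target has no stereocentre and is achiral, so there is no enantiomer to select and the SMILES is taken as given.

Locants: in each ring A, C1 carries the bridge carbon, C2 the oxygen substituent and C4 the OMe. Ring B is the guaiacyl ring. Cα is the chain carbon on ring A and Cβ the one on ring B.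

**Step 1**
Reactants: 1 2,2'-dihydroxy-4,4'-dimethoxybenzophenone (benzophenone-6)
Product: 2 bis(5-bromo-2-hydroxy-4-methoxyphenyl)methanone
Conditions: NBS (2.1 equiv), MeCN, 0 °C to rt
Reagents that add atoms: N-bromosuccinimide, O=C1CCC(=O)N1Br
Why: Electrophilic aromatic bromination goes to C5 of each ring because it is para to the free OH, ortho to OMe and unhindered, whereas C3 is squeezed between two oxygens and C6 is meta to both donors, the site preference also seen in halogenation and sulfonation of 2-hydroxy-4-methoxyaryl ketones; no stereocentre is formed.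

**Step 2**
Reactants: 2 bis(5-bromo-2-hydroxy-4-methoxyphenyl)methanone
Product: 3 bis[2-(benzyloxy)-5-bromo-4-methoxyphenyl]methanone
Conditions: BnBr (2.5 equiv), K2CO3 (3 equiv), DMF, 70 °C
Reagents that add atoms: benzyl bromide, BrCc1ccccc1
Why: Williamson ether synthesis in warm K2CO3/DMF breaks the O–H···O=C chelate and benzylates both phenoxides, giving ethers that tolerate lithium amides below 0 °C and are removed later on nickel; no stereocentre is formed.

**Step 3**
Reactants: 3 bis[2-(benzyloxy)-5-bromo-4-methoxyphenyl]methanone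
Product: 4 bis[2-(benzyloxy)-5-bromo-4-methoxyphenyl]methanol
Conditions: NaBH4 (2 equiv), THF–MeOH, 0 to 40 °C; aq. NaHCO3 work-up
Reagents that add atoms: none
Why: Borohydride 1,2-reduction of a diaryl ketone leaves aryl bromides and ethers untouched, the carbinol carbon bears two identical aryl groups and is therefore not a stereocentre, and its alkoxide later replaces a CH2 bridge that strong base would deprotonate.

**Step 4**
Reactants: 5 [4-(benzyloxy)-3-methoxyphenyl]methanol
Product: 6 1-(benzyloxy)-4-(chloromethyl)-2-methoxybenzene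
Conditions: SOCl2 (1.2 equiv), CH2Cl2, 0 °C
Reagents that add atoms: thionyl chloride, O=S(Cl)Cl
Why: Chlorodehydroxylation through the chlorosulfite is fast for this electron-rich benzylic alcohol and gives a crystalline chloride with only gaseous by-products; no stereocentre is formed.

**Step 5**
Reactants: 7 1,3-dithiane; 6 1-(benzyloxy)-4-(chloromethyl)-2-methoxybenzene
Product: 9 2-[4-(benzyloxy)-3-methoxybenzyl]-1,3-dithiane, via 2-lithio-1,3-dithiane 8 (not isolated)
Conditions: n-BuLi (1.05 equiv), THF, −30 °C, 2 h; then 6, −78 to 0 °C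
Reagents that add atoms: none
Why: Corey–Seebach alkylation, in which the sulfur-stabilised formyl anion equivalent displaces a primary benzylic chloride by SN2 and forms the Cα–Cβ bond; no stereocentre is formed.

**Step 6**
Reactants: 4 bis[2-(benzyloxy)-5-bromo-4-methoxyphenyl]methanol; 9 2-[4-(benzyloxy)-3-methoxybenzyl]-1,3-dithiane
Product: 16 bis{2-(benzyloxy)-4-methoxy-6-[2-(4-benzyloxy-3-methoxybenzyl)-1,3-dithian-2-yl]phenyl}methanol, via lithiated dithiane 10 (not isolated), via lithium carbinolate 11 (not isolated), via first aryne 12 (not isolated), via monoadduct alkoxide 13 (not isolated), via second aryne 14 (not isolated), via bisadduct alkoxide 15 (not isolated)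
Conditions: 9 (5 equiv), n-BuLi (5 equiv), THF, −30 °C, 2 h; lithium 2,2,6,6-tetramethylpiperidide (3.5 equiv, from the amine and n-BuLi), −78 °C; 4 in THF added over 1 h, −78 to −10 °C, 4 h; H2O
Reagents that add atoms: none
Why: Proposed new method: a twofold aryne cine substitution by a Corey–Seebach acyl anion equivalent, in which the first equivalent of amide base makes carbinolate 11 (so no acidic diarylmethane C–H is present), the amide then removes the only hydrogen next to each C–Br bond (C6–H, which also lies ortho to the lithium alkoxide), loss of LiBr gives a 3-methoxyaryne whose C4 methoxy group polarises the strained bond so that carbanion 10 attacks the distal carbon C6 and leaves the charge at C5 next to oxygen, where the free amine protonates it, and the sequence repeats on the second ring; a fully substituted carbanion is chosen on purpose because it leaves no dithiane C–H whose anion could close onto the second aryne to give a dihydroanthracene; the closest known reaction types are the cine substitution of 2-haloanisoles and 4-haloresorcinol diethers by lithiated nitriles or amide ions and the capture of arynes by organolithium reagents; the carbinol carbon is a stereocentre only in the unsymmetrical transients 12 to 14 (racemic) and not in 16.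

**Step 7**
Reactants: 16 bis{2-(benzyloxy)-4-methoxy-6-[2-(4-benzyloxy-3-methoxybenzyl)-1,3-dithian-2-yl]phenyl}methanol
Product: 17 2,2'-methylenebis{3-[2-(4-hydroxy-3-methoxyphenyl)ethyl]-5-methoxyphenol} (target)
Conditions: Raney Ni (W-2, large excess, in two charges), H2 (1 atm), EtOH–THF, reflux, 24 h
Reagents that add atoms: none
Why: Mozingo-type reductive desulfurization turns both thioketal carbons into CH2, and the same hydrogen-laden nickel hydrogenolyses the four aryl benzyl ethers and then the doubly benzylic carbinol, which is activated by the freed ortho-OH and the para-OMe and can be reduced through its o-quinone methide, while aryl methyl ethers and arenes are untouched; the product has no stereocentre.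

**Compound list**
1 | 2,2'-dihydroxy-4,4'-dimethoxybenzophenone (benzophenone-6) | COc1ccc(C(=O)c2ccc(OC)cc2O)c(O)c1 | starting material
2 | bis(5-bromo-2-hydroxy-4-methoxyphenyl)methanone | COc1cc(O)c(cc1Br)C(=O)c1cc(Br)c(OC)cc1O | intermediate
3 | bis[2-(benzyloxy)-5-bromo-4-methoxyphenyl]methanone | COc1cc(OCc2ccccc2)c(cc1Br)C(=O)c1cc(Br)c(OC)cc1OCc1ccccc1 | intermediate
4 | bis[2-(benzyloxy)-5-bromo-4-methoxyphenyl]methanol | COc1cc(OCc2ccccc2)c(cc1Br)C(O)c1cc(Br)c(OC)cc1OCc1ccccc1 | intermediate
5 | [4-(benzyloxy)-3-methoxyphenyl]methanol | COc1cc(CO)ccc1OCc1ccccc1 | starting material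
6 | 1-(benzyloxy)-4-(chloromethyl)-2-methoxybenzene | COc1cc(CCl)ccc1OCc1ccccc1 | intermediate
7 | 1,3-dithiane | C1CSCSC1 | starting material
8 | 2-lithio-1,3-dithiane | [Li]C1SCCCS1 | intermediate (not isolated)
9 | 2-[4-(benzyloxy)-3-methoxybenzyl]-1,3-dithiane | COc1cc(CC2SCCCS2)ccc1OCc1ccccc1 | intermediate
10 | 2-lithio-2-[4-(benzyloxy)-3-methoxybenzyl]-1,3-dithiane | COc1cc(CC2([Li])SCCCS2)ccc1OCc1ccccc1 | intermediate (not isolated)
11 | lithium bis[2-(benzyloxy)-5-bromo-4-methoxyphenyl]methanolate | COc1cc(OCc2ccccc2)c(cc1Br)C(O[Li])c1cc(Br)c(OC)cc1OCc1ccccc1 | intermediate (not isolated)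
12 | lithium [2-(benzyloxy)-5-bromo-4-methoxyphenyl][2-(benzyloxy)-4-methoxy-5,6-didehydrophenyl]methanolate (racemic) | [Li]OC(c1cc(Br)c(OC)cc1OCc1ccccc1)C1=C(OCc2ccccc2)C=C(OC)C#C1 | intermediate (not isolated)
13 | lithium [2-(benzyloxy)-5-bromo-4-methoxyphenyl]{2-(benzyloxy)-4-methoxy-6-[2-(4-benzyloxy-3-methoxybenzyl)-1,3-dithian-2-yl]phenyl}methanolate (racemic) | [Li]OC(c1cc(Br)c(OC)cc1OCc1ccccc1)c1c(OCc2ccccc2)cc(OC)cc1C1(Cc2ccc(OCc3ccccc3)c(OC)c2)SCCCS1 | intermediate (not isolated)
14 | lithium [2-(benzyloxy)-4-methoxy-5,6-didehydrophenyl]{2-(benzyloxy)-4-methoxy-6-[2-(4-benzyloxy-3-methoxybenzyl)-1,3-dithian-2-yl]phenyl}methanolate (racemic) | [Li]OC(C1=C(OCc2ccccc2)C=C(OC)C#C1)c1c(OCc2ccccc2)cc(OC)cc1C1(Cc2ccc(OCc3ccccc3)c(OC)c2)SCCCS1 | intermediate (not isolated)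
15 | lithium bis{2-(benzyloxy)-4-methoxy-6-[2-(4-benzyloxy-3-methoxybenzyl)-1,3-dithian-2-yl]phenyl}methanolate | [Li]OC(c1c(OCc2ccccc2)cc(OC)cc1C1(Cc2ccc(OCc3ccccc3)c(OC)c2)SCCCS1)c1c(OCc2ccccc2)cc(OC)cc1C1(Cc2ccc(OCc3ccccc3)c(OC)c2)SCCCS1 | intermediate (not isolated)
16 | bis{2-(benzyloxy)-4-methoxy-6-[2-(4-benzyloxy-3-methoxybenzyl)-1,3-dithian-2-yl]phenyl}methanol | OC(c1c(OCc2ccccc2)cc(OC)cc1C1(Cc2ccc(OCc3ccccc3)c(OC)c2)SCCCS1)c1c(OCc2ccccc2)cc(OC)cc1C1(Cc2ccc(OCc3ccccc3)c(OC)c2)SCCCS1 | intermediate
17 | 2,2'-methylenebis{3-[2-(4-hydroxy-3-methoxyphenyl)ethyl]-5-methoxyphenol} (achiral) | COc1cc(O)c(Cc2c(O)cc(OC)cc2CCc2ccc(O)c(OC)c2)c(CCc2ccc(O)c(OC)c2)c1 | target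

**Step count**
Total steps: 7.
Longest linear sequence: 5 (1 → 2 → 3 → 4 → 16 → 17). The side branch 5 → 6 → 9 joins at step 6.

**Three steps most likely to fail**

Step 6 (twofold aryne capture).
- The bulky carbanion must enter at C6 beside the carbinol carbon, so sterics oppose the electronic bias set by the methoxy group.
- The second addition takes place in an even more crowded molecule.
- Bromine migration after reversible C3 lithiation, and hydride transfer from the carbinolate to the aryne, are possible leaks.
- The fallback sets out from chloride 6 and comes back at target 17. It keeps the acyl anion logic but makes the bridge last.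
- 3-Hydroxy-5-methoxybenzaldehyde F1 is condensed with propane-1,3-dithiol (BF3·OEt2, CH2Cl2) to 3-(1,3-dithian-2-yl)-5-methoxyphenol F2.
- The O,C-dianion of F2 (n-BuLi, 2.1 equiv, THF) is benzylated on carbon by 6 to give 3-{2-[4-(benzyloxy)-3-methoxybenzyl]-1,3-dithian-2-yl}-5-methoxyphenol F3.
- Raney Ni under H2 strips sulfur and benzyl from F3 to give gigantol F4.
- The bromomagnesium phenoxide of F4 (EtMgBr) is heated with half an equivalent of paraformaldehyde in toluene. It is bridged ortho to the ring A oxygen and para to OMe, which gives 17.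

Step 7 (global reduction on nickel).
- Sulfided nickel loses hydrogenolysis activity, so partly benzylated material or retained carbinol may remain.
- The fallback sets out from 16 and comes back at 17. It separates sulfur removal from hydrogenolysis.
- Nickel boride Ni2B, made in the flask from NiCl2·6H2O and NaBH4 in MeOH–THF, removes only the sulfur. This gives bis{2-(benzyloxy)-6-[2-(4-benzyloxy-3-methoxyphenyl)ethyl]-4-methoxyphenyl}methanol F5.
- F5 is now free of catalyst poison. H2 over Pd/C in EtOH–AcOH cleaves its four benzyl ethers and the benzhydrylic C–O bond to give 17.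

Step 3 (carbinol 4).
- The tetraalkoxybenzhydrol ionises very easily. Ether formation, disproportionation or loss on silica could make it unusable.
- The fallback sets out from 2 and comes back at 17. It drops both the carbinol and the ring A benzyl groups.
- Ionic hydrogenation of 2 (Et3SiH, CF3CO2H) gives 2,2'-methylenebis(4-bromo-5-methoxyphenol) F6.
- In the dilithium bisphenoxide of F6, the two ortho oxido groups keep the CH2 bridge from being deprotonated. It is submitted to the aryne capture by 10 with two extra equivalents of lithium 2,2,6,6-tetramethylpiperidide. This gives 2,2'-methylenebis{3-[2-(4-benzyloxy-3-methoxybenzyl)-1,3-dithian-2-yl]-5-methoxyphenol} F7.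
- Raney Ni under H2 converts F7 into 17.

**Further compounds**
F1 | step 6 | 3-hydroxy-5-methoxybenzaldehyde | COc1cc(O)cc(C=O)c1
F2 | step 6 | 3-(1,3-dithian-2-yl)-5-methoxyphenol | COc1cc(O)cc(c1)C1SCCCS1
F3 | step 6 | 3-{2-[4-(benzyloxy)-3-methoxybenzyl]-1,3-dithian-2-yl}-5-methoxyphenol | COc1cc(O)cc(c1)C1(Cc2ccc(OCc3ccccc3)c(OC)c2)SCCCS1
F4 | step 6 | gigantol, 4-[2-(3-hydroxy-5-methoxyphenyl)ethyl]-2-methoxyphenol | COc1cc(O)cc(CCc2ccc(O)c(OC)c2)c1
F5 | step 7 | bis{2-(benzyloxy)-6-[2-(4-benzyloxy-3-methoxyphenyl)ethyl]-4-methoxyphenyl}methanol | OC(c1c(OCc2ccccc2)cc(OC)cc1CCc1ccc(OCc2ccccc2)c(OC)c1)c1c(OCc2ccccc2)cc(OC)cc1CCc1ccc(OCc2ccccc2)c(OC)c1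
F6 | step 3 | 2,2'-methylenebis(4-bromo-5-methoxyphenol) | COc1cc(O)c(Cc2cc(Br)c(OC)cc2O)cc1Br
F7 | step 3 | 2,2'-methylenebis{3-[2-(4-benzyloxy-3-methoxybenzyl)-1,3-dithian-2-yl]-5-methoxyphenol} | COc1cc(O)c(Cc2c(O)cc(OC)cc2C2(Cc3ccc(OCc4ccccc4)c(OC)c3)SCCCS2)c(c1)C1(Cc2ccc(OCc3ccccc3)c(OC)c2)SCCCS1
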